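Ring A is cut at C2′–C3′ and C1′–C6′ (primed locants: ring A) and is grown around the isopropyl methine from a chiral siloxyalkyne and 3-methoxy-2,4,4-trimethylcyclobutenone. One thermal operation makes both bonds, re-closes C3′–C4′ by 6π electrocyclisation and delivers the C5′ methoxy, C6′ methyl and C4′ gem-dimethyl groups in place. The step exploits the quaternary C4′ of ring A: with no hydrogen there, the annulation cannot end in a phenol and stops as the cyclohexa-2,4-dienone, silylated on the C1′ oxygen. The precursor is the (S)-configured alkyne carrying ring B as its C8a SEM ether and C5, C7 benzyl ethers. Ring C is closed afterwards by Mitsunobu etherification and Friedel–Crafts acylation at C4a.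

Key step: step 12

Remark (assumptions): ring A of the target is one enol tautomer of a C1′/C3′ β-diketone, so release of either enol gives the target; 1-methoxyprop-1-yne is taken as purchasable; the hand of BINAP in step 8 is the one that gives the (R)-acid, which a test run fixes.

Labels: ring A carbons carry primed locants, C1′ (C=O), C2′ (bears the methine), C3′ (enol carbon), C4′ (CMe2), C5′ (C–OMe), C6′ (C–Me); rings B and C carry flavanone numbering. SEM = 2-(trimethylsilyl)ethoxymethyl, TIPS = triisopropylsilyl, Bn = benzyl.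

Design notes: the C–H borylation is run on silyl ethers, because benzyl ethers would offer six unhindered aryl C–H bonds of their own to the [Ir(OMe)(cod)]2 catalyst. The hydrogenation is run on the free acid, because Ru(OAc)2(BINAP) needs a carboxylate to bind.

Step 1
Reactants: 1 2-methylresorcinol
Product: 2 1,3-bis(triisopropylsilyloxy)-2-methylbenzene
Conditions: i-Pr3SiCl, imidazole, DMF, 40 °C
Reagents that add atoms: triisopropylsilyl chloride, CC(C)[Si](Cl)(C(C)C)C(C)C
Why: Phenol silylation; the bulky silyl ethers have no aryl C–H bonds of their own and shield C4 and C6 of the ring for the next step.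

Step 2
Reactants: 2 1,3-bis(triisopropylsilyloxy)-2-methylbenzene
Product: 4 4-methyl-3,5-bis(triisopropylsilyloxy)phenol, via arylboronic pinacol ester 3 (not isolated)
Conditions: [Ir(OMe)(cod)]2 (cat.), 4,4'-di-tert-butyl-2,2'-bipyridine (cat.), B2pin2, THF, 80 °C; then KHSO5, acetone/H2O, rt
Reagents that add atoms: bis(pinacolato)diboron (boron of 3 only), CC1(C)OB(OC1(C)C)B1OC(C)(C)C(C)(C)O1; potassium peroxymonosulfate, [K+].[O-]S(=O)(=O)OO
Why: Sterically governed Ir-catalysed C–H borylation should take the only ring C–H without an ortho substituent (C5), and one-pot oxidation converts C–B into C–O, so the third oxygen arrives meta to the other two.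

Step 3
Reactants: 4 4-methyl-3,5-bis(triisopropylsilyloxy)phenol
Product: 5 1-(SEM-oxy)-4-methyl-3,5-bis(triisopropylsilyloxy)benzene
Conditions: SEMCl, i-Pr2NEt, CH2Cl2, 0 °C to rt
Reagents that add atoms: 2-(trimethylsilyl)ethoxymethyl chloride, C[Si](C)(C)CCOCCl
Why: Williamson-type O-alkylation with the chloromethyl ether marks the future C8a oxygen with a group that directs lithiation and leaves with fluoride.

Step 4
Reactants: 5 1-(SEM-oxy)-4-methyl-3,5-bis(triisopropylsilyloxy)benzene
Product: 7 1,3-bis(benzyloxy)-2-methyl-5-(SEM-oxy)benzene, via resorcinol bis-phenoxide 6 (not isolated)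
Conditions: Bu4NF, THF, 0 °C; then BnBr, rt
Reagents that add atoms: benzyl bromide, BrCc1ccccc1
Why: Fluoride cleaves the two aryl silyl ethers and the ammonium phenoxides undergo Williamson benzylation in the same flask, while the aryl SEM ether should resist fluoride at this temperature.

Step 5
Reactants: 7 1,3-bis(benzyloxy)-2-methyl-5-(SEM-oxy)benzene; 8 diethyl oxalate
Product: 10 ethyl 2-[2,4-bis(benzyloxy)-3-methyl-6-(SEM-oxy)phenyl]-2-oxoacetate, via aryllithium 9 (not isolated)
Conditions: n-BuLi, THF, 0 °C; then cannulated into 8 (3 equiv), THF, −78 °C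
Reagents that add atoms: none
Why: Directed ortho-metalation between the SEM ether and a benzyl ether (the two free ring positions are equivalent), then acyl substitution on excess oxalate by inverse addition, which should stop at the α-keto ester.

Step 6
Reactants: 10 ethyl 2-[2,4-bis(benzyloxy)-3-methyl-6-(SEM-oxy)phenyl]-2-oxoacetate
Product: 11 ethyl 2-[2,4-bis(benzyloxy)-3-methyl-6-(SEM-oxy)phenyl]-3-methylbut-2-enoate
Conditions: i-PrPPh3I, n-BuLi, THF, 0 °C; then 10, 0 to 60 °C
Reagents that add atoms: isopropyltriphenylphosphonium iodide, CC(C)[P+](c1ccccc1)(c1ccccc1)c1ccccc1.[I-]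
Why: Wittig olefination; the ketone of an α-keto ester is activated and cannot enolise, so the isopropylidene ylide should add there and not to the ester.

Step 7
Reactants: 11 ethyl 2-[2,4-bis(benzyloxy)-3-methyl-6-(SEM-oxy)phenyl]-3-methylbut-2-enoate
Product: 12 2-[2,4-bis(benzyloxy)-3-methyl-6-(SEM-oxy)phenyl]-3-methylbut-2-enoic acid
Conditions: KOH, EtOH/H2O, 80 °C; then aq. HCl to pH 4, 0 °C
Reagents that add atoms: potassium hydroxide, [K+].[OH-]
Why: Saponification frees the carboxylic acid that the hydrogenation catalyst needs as its anchor; aryl benzyl and SEM ethers are stable to hot alkali.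

Step 8
Reactants: 12 2-[2,4-bis(benzyloxy)-3-methyl-6-(SEM-oxy)phenyl]-3-methylbut-2-enoic acid
Product: 13 (R)-2-[2,4-bis(benzyloxy)-3-methyl-6-(SEM-oxy)phenyl]-3-methylbutanoic acid
Conditions: enantiopure Ru(OAc)2(BINAP) (cat.), H2 (100 bar), Et3N (1 equiv), MeOH, 50 °C
Reagents that add atoms: none
Why: Carboxylate-directed asymmetric hydrogenation of a 2-aryl-3-methylbut-2-enoic acid, a substrate class established for Ru(OAc)2(BINAP)-type catalysts; the C2-symmetric ligand selects the alkene face and sets the methine as (R), and benzyl ethers are inert to this homogeneous catalyst.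

Step 9
Reactants: 13 (R)-2-[2,4-bis(benzyloxy)-3-methyl-6-(SEM-oxy)phenyl]-3-methylbutanoic acid
Product: 14 methyl (R)-2-[2,4-bis(benzyloxy)-3-methyl-6-(SEM-oxy)phenyl]-3-methylbutanoate
Conditions: MeI, K2CO3, DMF, rt
Reagents that add atoms: iodomethane, CI
Why: SN2 O-methylation of the carboxylate gives the ester needed for homologation under conditions too mild to enolise the crowded α-position.

Step 10
Reactants: 14 methyl (R)-2-[2,4-bis(benzyloxy)-3-methyl-6-(SEM-oxy)phenyl]-3-methylbutanoate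
Product: 17 {[(3S)-3-[2,4-bis(benzyloxy)-3-methyl-6-(SEM-oxy)phenyl]-4-methylpent-1-yn-1-yl]oxy}triisopropylsilane, via dibromomethyl ketone enolate 15 (not isolated), via lithium ynolate 16 (not isolated)
Conditions: CH2Br2, LiTMP (lithium 2,2,6,6-tetramethylpiperidide), THF, −90 °C, then 14; LiN(SiMe3)2; n-BuLi, −78 to 0 °C; i-Pr3SiOTf, −78 °C
Reagents that add atoms: dibromomethane, BrCBr; triisopropylsilyl trifluoromethanesulfonate, CC(C)[Si](OS(=O)(=O)C(F)(F)F)(C(C)C)C(C)C
Why: Kowalski ester homologation interrupted at the ynolate: acylation of dibromomethyllithium, bromine–lithium exchange and 1,2-shift of the chiral alkyl group with retention give the ynolate, which the bulky silyl triflate should trap on oxygen (the descriptor changes to S only through the priority rules).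

Step 11
Reactants: 18 isobutyryl chloride; 19 1-methoxyprop-1-yne
Product: 21 3-methoxy-2,4,4-trimethylcyclobut-2-en-1-one, via dimethylketene 20 (not isolated)
Conditions: Et3N, CH2Cl2, 0 °C to reflux
Reagents that add atoms: none
Why: Ketene–ynol ether [2+2] cycloaddition; the nucleophilic methyl-bearing alkyne carbon bonds to the ketene carbonyl carbon, which places methoxy on C3 and the gem-dimethyl group on C4.

Step 12
Reactants: 17 {[(3S)-3-[2,4-bis(benzyloxy)-3-methyl-6-(SEM-oxy)phenyl]-4-methylpent-1-yn-1-yl]oxy}triisopropylsilane; 21 3-methoxy-2,4,4-trimethylcyclobut-2-en-1-one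
Product: 25 2-{(1R)-1-[2,4-bis(benzyloxy)-3-methyl-6-(SEM-oxy)phenyl]-2-methylpropyl}-5-methoxy-4,6,6-trimethyl-3-(triisopropylsilyloxy)cyclohexa-2,4-dien-1-one, via vinylketene 22 (not isolated), via alkenylcyclobutenone 23 (not isolated), via dienylketene 24 (not isolated)
Conditions: PhMe, 100 °C, sealed tube, argon, 21 in excess
Reagents that add atoms: none
Why: Proposed new method: heat opens 21 by 4π electrocyclic ring opening to vinylketene 22, whose ketene carbon (future C3′) is attacked by the nucleophilic, methine-bearing alkyne carbon (future C2′) in a [2+2] that also joins the oxygenated alkyne carbon (C1′) to the methyl-bearing ketene α-carbon (C6′), giving 23; 4π opening of 23 gives dienylketene 24, whose ketene carbon closes onto the dimethyl terminus. The closest known reaction is the vinylketene–alkyne benzannulation of cyclobutenones with siloxyalkynes (Danheiser annulation), where the same cascade ends in tautomerisation to a phenol; here C4′ is quaternary, so the product should persist as the 6,6-dimethylcyclohexa-2,4-dienone, the ring to which dienylketenes are known to close thermally. Ring A is closed by a thermal disrotatory 6π electrocyclisation that re-forms C3′–C4′, after the two new σ bonds C2′–C3′ and C1′–C6′ are made intermolecularly. No stereocentre is created: the propargylic methine takes part in no bond change and has no acidic or ionisable neighbour under neutral thermal conditions, so its configuration should be carried through (the descriptor becomes R only through the priority rules). The selectivity needed is the regiochemistry of the [2+2], secured by the oxygen polarisation of the ynol ether against the electrophilic ketene carbon. Ketene dimerisation and a 1,5-hydrogen shift in 22 must also be outrun, which the electron-rich alkyne and the excess of 21 should help.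

Step 13
Reactants: 25 2-{(1R)-1-[2,4-bis(benzyloxy)-3-methyl-6-(SEM-oxy)phenyl]-2-methylpropyl}-5-methoxy-4,6,6-trimethyl-3-(triisopropylsilyloxy)cyclohexa-2,4-dien-1-one
Product: 27 3-(benzyloxy)-2-{(1R)-1-[2,4-bis(benzyloxy)-3-methyl-6-(SEM-oxy)phenyl]-2-methylpropyl}-5-methoxy-4,6,6-trimethylcyclohexa-2,4-dien-1-one, via cesium enolate 26 (not isolated)
Conditions: CsF, BnBr, DMF, 0 °C to rt
Reagents that add atoms: benzyl bromide, BrCc1ccccc1
Why: Fluoride desilylation gives the β-diketone enolate, which should alkylate on oxygen because C2′ is blocked by its bulky substituent; a regioisomer benzylated on the C3′ oxygen, if formed, converges in step 18.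

Step 14
Reactants: 27 3-(benzyloxy)-2-{(1R)-1-[2,4-bis(benzyloxy)-3-methyl-6-(SEM-oxy)phenyl]-2-methylpropyl}-5-methoxy-4,6,6-trimethylcyclohexa-2,4-dien-1-one
Product: 28 3-(benzyloxy)-2-{(1R)-1-[2,4-bis(benzyloxy)-6-hydroxy-3-methylphenyl]-2-methylpropyl}-5-methoxy-4,6,6-trimethylcyclohexa-2,4-dien-1-one
Conditions: Bu4NF, THF/DMPU, 60 °C; pH 7 buffer work-up
Reagents that add atoms: none
Why: Fluoride attack on silicon fragments the SEM group (loss of fluorotrimethylsilane, ethene and formaldehyde) and frees the C8a phenol; benzyl aryl ethers and the doubly donor-substituted, crowded benzyl enol ether should not react with fluoride or the phenoxide.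

Step 15
Reactants: 28 3-(benzyloxy)-2-{(1R)-1-[2,4-bis(benzyloxy)-6-hydroxy-3-methylphenyl]-2-methylpropyl}-5-methoxy-4,6,6-trimethylcyclohexa-2,4-dien-1-one; 29 ethyl (R)-3-hydroxy-3-phenylpropanoate
Product: 30 ethyl (3S)-3-{3,5-bis(benzyloxy)-2-[(1R)-1-(2-benzyloxy-4-methoxy-3,5,5-trimethyl-6-oxocyclohexa-1,3-dien-1-yl)-2-methylpropyl]-4-methylphenoxy}-3-phenylpropanoate
Conditions: PPh3, DIAD, PhMe, 0 °C to rt
Reagents that add atoms: none
Why: Mitsunobu etherification; the phenol is the only acidic site and displaces the activated carbinol with inversion, so the (R)-alcohol sets the future C2 as (S).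

Step 16
Reactants: 30 ethyl (3S)-3-{3,5-bis(benzyloxy)-2-[(1R)-1-(2-benzyloxy-4-methoxy-3,5,5-trimethyl-6-oxocyclohexa-1,3-dien-1-yl)-2-methylpropyl]-4-methylphenoxy}-3-phenylpropanoate
Product: 31 (3S)-3-{3,5-bis(benzyloxy)-2-[(1R)-1-(2-benzyloxy-4-methoxy-3,5,5-trimethyl-6-oxocyclohexa-1,3-dien-1-yl)-2-methylpropyl]-4-methylphenoxy}-3-phenylpropanoic acid
Conditions: LiOH, THF/H2O, 0 °C to rt; then aq. HCl to pH 4
Reagents that add atoms: lithium hydroxide, [Li+].[OH-]
Why: Saponification without alcohol co-solvent should be faster than deprotonation α to the ester, so the β-aryloxy group should not be eliminated; the crowded benzyl enol ether is spared.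

Step 17
Reactants: 31 (3S)-3-{3,5-bis(benzyloxy)-2-[(1R)-1-(2-benzyloxy-4-methoxy-3,5,5-trimethyl-6-oxocyclohexa-1,3-dien-1-yl)-2-methylpropyl]-4-methylphenoxy}-3-phenylpropanoic acid
Product: 33 (2S)-5,7-bis(benzyloxy)-8-[(1R)-1-(2-benzyloxy-4-methoxy-3,5,5-trimethyl-6-oxocyclohexa-1,3-dien-1-yl)-2-methylpropyl]-6-methyl-2-phenylchroman-4-one, via mixed trifluoroacetic anhydride 32 (not isolated)
Conditions: (CF3CO)2O, CH2Cl2, 0 °C; NaHCO3 quench
Reagents that add atoms: none
Why: Intramolecular Friedel–Crafts acylation; C4a is the only free ring position and is ortho or para to three oxygens, so the mixed anhydride should close ring C without a Lewis acid, which spares the benzyl ethers and the C2–O bond.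

Step 18
Reactants: 33 (2S)-5,7-bis(benzyloxy)-8-[(1R)-1-(2-benzyloxy-4-methoxy-3,5,5-trimethyl-6-oxocyclohexa-1,3-dien-1-yl)-2-methylpropyl]-6-methyl-2-phenylchroman-4-one
Product: 34 (2S)-5,7-dihydroxy-8-[(1R)-1-(2-hydroxy-4-methoxy-3,3,5-trimethyl-6-oxocyclohexa-1,4-dien-1-yl)-2-methylpropyl]-6-methyl-2-phenylchroman-4-one (CNP0320113.1)
Conditions: H2 (1 bar), Pd/C (palladium on carbon), EtOAc, rt, stopped after three equivalents of H2
Reagents that add atoms: none
Why: Hydrogenolysis of the three O-benzyl groups under neutral conditions frees both phenols and the ring A enol, whose two enol forms interconvert by proton transfer, so the product is the target as drawn (C1′ carbonyl, C3′ enol); the cyclic C2–O bond and the tetrasubstituted push–pull alkenes of ring A should be slow to reduce.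

Compound list
1 | 2-methylresorcinol | Cc1c(O)cccc1O | starting material
2 | 1,3-bis(triisopropylsilyloxy)-2-methylbenzene | Cc1c(O[Si](C(C)C)(C(C)C)C(C)C)cccc1O[Si](C(C)C)(C(C)C)C(C)C | intermediate
3 | 2-[4-methyl-3,5-bis(triisopropylsilyloxy)phenyl]-4,4,5,5-tetramethyl-1,3,2-dioxaborolane | Cc1c(O[Si](C(C)C)(C(C)C)C(C)C)cc(B2OC(C)(C)C(C)(C)O2)cc1O[Si](C(C)C)(C(C)C)C(C)C | intermediate (not isolated)
4 | 4-methyl-3,5-bis(triisopropylsilyloxy)phenol | Cc1c(O[Si](C(C)C)(C(C)C)C(C)C)cc(O)cc1O[Si](C(C)C)(C(C)C)C(C)C | intermediate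
5 | 1-(SEM-oxy)-4-methyl-3,5-bis(triisopropylsilyloxy)benzene | Cc1c(O[Si](C(C)C)(C(C)C)C(C)C)cc(OCOCC[Si](C)(C)C)cc1O[Si](C(C)C)(C(C)C)C(C)C | intermediate
6 | 2-methyl-5-(SEM-oxy)benzene-1,3-diol, present as its bis(tetrabutylammonium) phenoxide | Cc1c(O)cc(OCOCC[Si](C)(C)C)cc1O | intermediate (not isolated)
7 | 1,3-bis(benzyloxy)-2-methyl-5-(SEM-oxy)benzene | Cc1c(OCc2ccccc2)cc(OCOCC[Si](C)(C)C)cc1OCc1ccccc1 | intermediate
8 | diethyl oxalate | CCOC(=O)C(=O)OCC | starting material
9 | [2,4-bis(benzyloxy)-3-methyl-6-(SEM-oxy)phenyl]lithium | [Li]c1c(OCOCC[Si](C)(C)C)cc(OCc2ccccc2)c(C)c1OCc1ccccc1 | intermediate (not isolated)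
10 | ethyl 2-[2,4-bis(benzyloxy)-3-methyl-6-(SEM-oxy)phenyl]-2-oxoacetate | CCOC(=O)C(=O)c1c(OCOCC[Si](C)(C)C)cc(OCc2ccccc2)c(C)c1OCc1ccccc1 | intermediate
11 | ethyl 2-[2,4-bis(benzyloxy)-3-methyl-6-(SEM-oxy)phenyl]-3-methylbut-2-enoate | CCOC(=O)C(=C(C)C)c1c(OCOCC[Si](C)(C)C)cc(OCc2ccccc2)c(C)c1OCc1ccccc1 | intermediate
12 | 2-[2,4-bis(benzyloxy)-3-methyl-6-(SEM-oxy)phenyl]-3-methylbut-2-enoic acid | CC(C)=C(C(=O)O)c1c(OCOCC[Si](C)(C)C)cc(OCc2ccccc2)c(C)c1OCc1ccccc1 | intermediate
13 | (R)-2-[2,4-bis(benzyloxy)-3-methyl-6-(SEM-oxy)phenyl]-3-methylbutanoic acid | CC(C)[C@@H](C(=O)O)c1c(OCOCC[Si](C)(C)C)cc(OCc2ccccc2)c(C)c1OCc1ccccc1 | intermediate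
14 | methyl (R)-2-[2,4-bis(benzyloxy)-3-methyl-6-(SEM-oxy)phenyl]-3-methylbutanoate | CC(C)[C@@H](C(=O)OC)c1c(OCOCC[Si](C)(C)C)cc(OCc2ccccc2)c(C)c1OCc1ccccc1 | intermediate
15 | (R)-1,1-dibromo-3-[2,4-bis(benzyloxy)-3-methyl-6-(SEM-oxy)phenyl]-4-methylpentan-2-one, present as its lithium enolate | CC(C)[C@@H](C(=O)C(Br)Br)c1c(OCOCC[Si](C)(C)C)cc(OCc2ccccc2)c(C)c1OCc1ccccc1 | intermediate (not isolated)
16 | lithium (S)-3-[2,4-bis(benzyloxy)-3-methyl-6-(SEM-oxy)phenyl]-4-methylpent-1-yn-1-olate | CC(C)[C@@H](C#CO[Li])c1c(OCOCC[Si](C)(C)C)cc(OCc2ccccc2)c(C)c1OCc1ccccc1 | intermediate (not isolated)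
17 | {[(3S)-3-[2,4-bis(benzyloxy)-3-methyl-6-(SEM-oxy)phenyl]-4-methylpent-1-yn-1-yl]oxy}triisopropylsilane | CC(C)[C@@H](C#CO[Si](C(C)C)(C(C)C)C(C)C)c1c(OCOCC[Si](C)(C)C)cc(OCc2ccccc2)c(C)c1OCc1ccccc1 | intermediate (key-step precursor)
18 | isobutyryl chloride | CC(C)C(=O)Cl | starting material
19 | 1-methoxyprop-1-yne | COC#CC | starting material
20 | dimethylketene | CC(C)=C=O | intermediate (not isolated)
21 | 3-methoxy-2,4,4-trimethylcyclobut-2-en-1-one | COC1=C(C)C(=O)C1(C)C | intermediate (key-step precursor)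
22 | 3-methoxy-2,4-dimethylpenta-1,3-dien-1-one (vinylketene) | O=C=C(C)C(OC)=C(C)C | intermediate (not isolated)
23 | 2-{(1R)-1-[2,4-bis(benzyloxy)-3-methyl-6-(SEM-oxy)phenyl]-2-methylpropyl}-4-(1-methoxy-2-methylprop-1-en-1-yl)-4-methyl-3-(triisopropylsilyloxy)cyclobut-2-en-1-one, both C4 epimers | COC(=C(C)C)C1(C)C(O[Si](C(C)C)(C(C)C)C(C)C)=C([C@@H](c2c(OCOCC[Si](C)(C)C)cc(OCc3ccccc3)c(C)c2OCc2ccccc2)C(C)C)C1=O | intermediate (not isolated)
24 | dienylketene with the methoxyvinyl group cis to the ketene-bearing carbon, (R) at the methine | COC(=C(C)C)/C(C)=C(/O[Si](C(C)C)(C(C)C)C(C)C)C(=C=O)[C@@H](c1c(OCOCC[Si](C)(C)C)cc(OCc2ccccc2)c(C)c1OCc1ccccc1)C(C)C | intermediate (not isolated)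
25 | 2-{(1R)-1-[2,4-bis(benzyloxy)-3-methyl-6-(SEM-oxy)phenyl]-2-methylpropyl}-5-methoxy-4,6,6-trimethyl-3-(triisopropylsilyloxy)cyclohexa-2,4-dien-1-one | COC1=C(C)C(O[Si](C(C)C)(C(C)C)C(C)C)=C([C@@H](c2c(OCOCC[Si](C)(C)C)cc(OCc3ccccc3)c(C)c2OCc2ccccc2)C(C)C)C(=O)C1(C)C | intermediate (key-step product)
26 | 2-{(1R)-1-[2,4-bis(benzyloxy)-3-methyl-6-(SEM-oxy)phenyl]-2-methylpropyl}-3-hydroxy-5-methoxy-4,4,6-trimethylcyclohexa-2,5-dien-1-one, present as its cesium enolate | COC1=C(C)C(=O)C([C@@H](c2c(OCOCC[Si](C)(C)C)cc(OCc3ccccc3)c(C)c2OCc2ccccc2)C(C)C)=C(O)C1(C)C | intermediate (not isolated)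
27 | 3-(benzyloxy)-2-{(1R)-1-[2,4-bis(benzyloxy)-3-methyl-6-(SEM-oxy)phenyl]-2-methylpropyl}-5-methoxy-4,6,6-trimethylcyclohexa-2,4-dien-1-one | COC1=C(C)C(OCc2ccccc2)=C([C@@H](c2c(OCOCC[Si](C)(C)C)cc(OCc3ccccc3)c(C)c2OCc2ccccc2)C(C)C)C(=O)C1(C)C | intermediate
28 | 3-(benzyloxy)-2-{(1R)-1-[2,4-bis(benzyloxy)-6-hydroxy-3-methylphenyl]-2-methylpropyl}-5-methoxy-4,6,6-trimethylcyclohexa-2,4-dien-1-one | COC1=C(C)C(OCc2ccccc2)=C([C@@H](c2c(O)cc(OCc3ccccc3)c(C)c2OCc2ccccc2)C(C)C)C(=O)C1(C)C | intermediate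
29 | ethyl (R)-3-hydroxy-3-phenylpropanoate | CCOC(=O)C[C@@H](O)c1ccccc1 | starting material
30 | ethyl (3S)-3-{3,5-bis(benzyloxy)-2-[(1R)-1-(2-benzyloxy-4-methoxy-3,5,5-trimethyl-6-oxocyclohexa-1,3-dien-1-yl)-2-methylpropyl]-4-methylphenoxy}-3-phenylpropanoate | COC1=C(C)C(OCc2ccccc2)=C([C@@H](c2c(O[C@@H](CC(=O)OCC)c3ccccc3)cc(OCc3ccccc3)c(C)c2OCc2ccccc2)C(C)C)C(=O)C1(C)C | intermediate
31 | (3S)-3-{3,5-bis(benzyloxy)-2-[(1R)-1-(2-benzyloxy-4-methoxy-3,5,5-trimethyl-6-oxocyclohexa-1,3-dien-1-yl)-2-methylpropyl]-4-methylphenoxy}-3-phenylpropanoic acid | COC1=C(C)C(OCc2ccccc2)=C([C@@H](c2c(O[C@@H](CC(=O)O)c3ccccc3)cc(OCc3ccccc3)c(C)c2OCc2ccccc2)C(C)C)C(=O)C1(C)C | intermediate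
32 | mixed anhydride of 31 with trifluoroacetic acid | COC1=C(C)C(OCc2ccccc2)=C([C@@H](c2c(O[C@@H](CC(=O)OC(=O)C(F)(F)F)c3ccccc3)cc(OCc3ccccc3)c(C)c2OCc2ccccc2)C(C)C)C(=O)C1(C)C | intermediate (not isolated)
33 | (2S)-5,7-bis(benzyloxy)-8-[(1R)-1-(2-benzyloxy-4-methoxy-3,5,5-trimethyl-6-oxocyclohexa-1,3-dien-1-yl)-2-methylpropyl]-6-methyl-2-phenylchroman-4-one | COC1=C(C)C(OCc2ccccc2)=C([C@@H](c2c(OCc3ccccc3)c(C)c(OCc3ccccc3)c3c2O[C@H](c2ccccc2)CC3=O)C(C)C)C(=O)C1(C)C | intermediate
34 | (2S)-5,7-dihydroxy-8-[(1R)-1-(2-hydroxy-4-methoxy-3,3,5-trimethyl-6-oxocyclohexa-1,4-dien-1-yl)-2-methylpropyl]-6-methyl-2-phenylchroman-4-one | COC1=C(C)C(=O)C([C@@H](c2c(O)c(C)c(O)c3c2O[C@H](c2ccccc2)CC3=O)C(C)C)=C(O)C1(C)C | target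

Total step count: 18. Longest linear sequence: 17 steps (steps 1–10 and 12–18 from 2-methylresorcinol); step 11 is a one-step side branch.

Steps most likely to fail

Step 12. The vinylketene may be drained by a 1,5-hydrogen shift from a terminal methyl or by dimerisation before the crowded alkyne traps it, and closure onto the fully substituted terminus may be slow enough for the siloxyalkyne to rearrange. The fallback sets out from 17 and comes back at 25. Compound 17 is heated with 3-methoxy-2,4-dimethylcyclobut-2-en-1-one F1 (made like 21, from propanoyl chloride, Et3N and 19), which keeps a hydrogen on C4. The ordinary vinylketene–alkyne benzannulation (Danheiser annulation) then ends, after tautomerisation, in 2-{(1R)-1-[2,4-bis(benzyloxy)-3-methyl-6-(SEM-oxy)phenyl]-2-methylpropyl}-5-methoxy-4,6-dimethyl-3-(triisopropylsilyloxy)phenol F2, with the free hydroxyl on C3′. Alkylative dearomatisation of its lithium phenoxide (t-BuOLi, MeI, toluene) should put the second methyl on C4′, since the other ortho carbon C2′ is blocked, and gives 25.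

Step 8. The two ortho alkoxy groups of the twisted aryl ring sit over both faces of the tetrasubstituted alkene, so binding to ruthenium may stall or the facial selection may be poor. The fallback sets out from 11 and comes back at 14. Electron-transfer conjugate reduction with Mg in MeOH, which does not need access of a metal complex to the alkene and transesterifies at the same time, should give methyl (RS)-2-[2,4-bis(benzyloxy)-3-methyl-6-(SEM-oxy)phenyl]-3-methylbutanoate F3. The racemate is resolved by preparative chromatography on a chiral stationary phase, and the (R)-ester is 14.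

Step 10. Dibromomethyllithium may add too slowly to the crowded ester carbonyl before it decomposes, and the amide bases may instead remove the benzylic α-hydrogen, with loss of configuration. The fallback sets out from 13 and comes back at 16, which is silylated as in step 10. LiAlH4 reduces 13 to (R)-2-[2,4-bis(benzyloxy)-3-methyl-6-(SEM-oxy)phenyl]-3-methylbutan-1-ol F4. Dess–Martin periodinane then gives (R)-2-[2,4-bis(benzyloxy)-3-methyl-6-(SEM-oxy)phenyl]-3-methylbutanal F5. Corey–Fuchs olefination (CBr4, PPh3) gives (S)-1,1-dibromo-3-[2,4-bis(benzyloxy)-3-methyl-6-(SEM-oxy)phenyl]-4-methylpent-1-ene F6. Two equivalents of n-BuLi at −78 °C give lithium (S)-3-[2,4-bis(benzyloxy)-3-methyl-6-(SEM-oxy)phenyl]-4-methylpent-1-yn-1-ide F7, which is oxidised at the remote alkyne terminus with lithium tert-butyl peroxide to the ynolate 16.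

Further compounds
F1 | step 12 | 3-methoxy-2,4-dimethylcyclobut-2-en-1-one | COC1=C(C)C(=O)C1C
F2 | step 12 | 2-{(1R)-1-[2,4-bis(benzyloxy)-3-methyl-6-(SEM-oxy)phenyl]-2-methylpropyl}-5-methoxy-4,6-dimethyl-3-(triisopropylsilyloxy)phenol | COc1c(C)c(O)c([C@@H](c2c(OCOCC[Si](C)(C)C)cc(OCc3ccccc3)c(C)c2OCc2ccccc2)C(C)C)c(O[Si](C(C)C)(C(C)C)C(C)C)c1C
F3 | step 8 | methyl (RS)-2-[2,4-bis(benzyloxy)-3-methyl-6-(SEM-oxy)phenyl]-3-methylbutanoate | CC(C)C(C(=O)OC)c1c(OCOCC[Si](C)(C)C)cc(OCc2ccccc2)c(C)c1OCc1ccccc1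
F4 | step 10 | (R)-2-[2,4-bis(benzyloxy)-3-methyl-6-(SEM-oxy)phenyl]-3-methylbutan-1-ol | CC(C)[C@@H](CO)c1c(OCOCC[Si](C)(C)C)cc(OCc2ccccc2)c(C)c1OCc1ccccc1
F5 | step 10 | (R)-2-[2,4-bis(benzyloxy)-3-methyl-6-(SEM-oxy)phenyl]-3-methylbutanal | CC(C)[C@@H](C=O)c1c(OCOCC[Si](C)(C)C)cc(OCc2ccccc2)c(C)c1OCc1ccccc1
F6 | step 10 | (S)-1,1-dibromo-3-[2,4-bis(benzyloxy)-3-methyl-6-(SEM-oxy)phenyl]-4-methylpent-1-ene | CC(C)[C@@H](C=C(Br)Br)c1c(OCOCC[Si](C)(C)C)cc(OCc2ccccc2)c(C)c1OCc1ccccc1
F7 | step 10 | lithium (S)-3-[2,4-bis(benzyloxy)-3-methyl-6-(SEM-oxy)phenyl]-4-methylpent-1-yn-1-ide | CC(C)[C@@H](C#C[Li])c1c(OCOCC[Si](C)(C)C)cc(OCc2ccccc2)c(C)c1OCc1ccccc1
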